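## Structural features

The target is an ester that joins two carbocycles through one oxygen. Ring A is a benzoic acid with a free phenol at C4 flanked by two 3-methylbut-2-enyl (prenyl) chains at C3 and C5. Ring B is a 4-methylcyclohex-3-ene whose C1 carries both the ester oxygen and an isopropyl group, that is, the terpinen-4-ol skeleton. C1 of ring B is the only stereocentre; it is fully substituted and (R), with no neighbouring stereocentre. Its chirality rests only on the fact that one ring arm (C2–C3) leads into the C3=C4 alkene while the other (C6–C5) is saturated.

The fragile groups are: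
- the three trisubstituted alkenes (acid would close the prenyl chains onto the phenol as chromans and would isomerise or hydrate the ring alkene);
- the tertiary, homoallylic ester (E1 loss of the acid towards a p-menthadiene);
- the electron-rich phenol (oxidation).

The real difficulty is twofold: making a C–O ester bond at a tertiary carbon shielded by isopropyl, and telling apart two ring arms that differ only three bonds away from the stereocentre. The key step uses the 1,4-relationship in ring B between C1 (O, isopropyl) and the methyl-bearing C4. This is the para relationship of 4-isopropylphenol, whose para carbon becomes C1 and whose phenolic carbon becomes C4. Oxidative dearomatisation lets the carboxylate of ring A add to that carbon while it is cationic. The resulting cyclohexadienone has a mirror plane through C1 and C4, so the stereochemical problem becomes the differentiation of two enantiotopic enone units.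

## Logic of the disconnections

**15 ⇐ 14.** The phenolic O–H is traced back to an O–Si bond. The phenol of ring A has to stay masked through an oxidation, two hydride reductions and a cross-coupling. A silyl ether comes off with buffered fluoride, which touches neither the tertiary ester nor the alkenes. The demand is that unmasking is not acidic.

**14 ⇐ 13.** The C4–CH3 bond of ring B is cut. A methyl group on an sp2 carbon is best delivered to an alkenyl electrophile, and the enol sulfonate in 13 encodes the alkene position. The forward coupling must leave the homoallylic ester at C1 alone.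

**13 ⇐ 11 (through 12).** The enol O–S bond and one C2–H bond are removed. This leads to an enone whose C2=C3 bond marks the side of the ring that will carry the alkene. The forward step must add hydride 1,4 and must not let the enolate 12 move to the other α-carbon, since that would give the mirror-image sulfonate.

**11 ⇐ 10.** The C5–H and C6–H bonds are removed. The stereocentre disappears and 10 is achiral, with two enantiotopic enone units. The forward step needs a chiral catalyst that reduces one of them and stops.

**10 ⇐ 7 + 8 (through 9).** The alkyl C1–O bond of the ester is cut. This makes the hindered bond by nucleophile-on-cation instead of by acylation of a tertiary alcohol, and both halves become simple aromatics. The forward step needs para attack, needs the carboxylate of 7 to be the only competent nucleophile present, and needs the phenol of 7 to be masked so that only 8 is oxidised.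

**7 ⇐ 5 (through 6).** The aryl C–CO2H bond is cut. Placing the carboxyl group last lets the acid appear with the silyl ether already in place; no ester has to be saponified next to an aryl silyl ether, and no silyl ester has to be cleaved selectively. The forward metalation must tolerate the silyl ether and the prenyl chains.

**5 ⇐ 4.** The O–Si bond is cut. Silylation must come before metalation (acidic O–H) and before the oxidation in which 7 takes part.

**4 ⇐ 1 + 2.** The two aryl–CH2 bonds ortho to oxygen are cut. Both starting materials are commercial, and the para position of 1 is blocked by the halogen that later becomes the carboxyl group. The forward step needs C- over O-alkylation and attack at the primary carbon of 2.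

## Other disconnections considered

**Alternative 1:** The cut is the C3=C4 double bond of ring B.

- *Forward step:* the open-chain tertiary ester (4R)-7-methyl-4-(propan-2-yl)octa-1,7-dien-4-yl 4-[(tert-butyldimethylsilyl)oxy]-3,5-bis(3-methylbut-2-en-1-yl)benzoate A2 would be closed with second-generation Grubbs catalyst to the silylated terpinenyl ester A3, which is identical with 14. A2 would come from acylation of the carbinol (4R)-7-methyl-4-(propan-2-yl)octa-1,7-dien-4-ol A1. The configuration of A1 would go back to a Sharpless epoxidation of a 2-isopropyl allylic alcohol and two successive epoxide openings.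
- *In its favour:* closure to a cyclohexene is easy and is pulled forward by a gaseous by-product. The alkene can only form where the two arms put it, so the regiochemical question that the chosen plan solves with a regiodefined enolate does not arise; on this point Alternative 1 is the better plan. The sense of the epoxidation follows from the tartrate used, whereas the sense of the copper hydride desymmetrisation must first be established; this is a second point for Alternative 1.
- *Against it:* the two arms on the carbinol differ by one methylene, so A1 has to be built arm by arm over five to six steps. A1 is a tertiary alcohol next to isopropyl, and its acylation with a bulky aroyl donor is exactly the bond formation the chosen plan avoids; forcing conditions invite elimination. A2 holds four alkenes, and the ruthenium carbene can enter the prenyl groups by cross-metathesis.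
- *Comparison:* both plans reach the same silyl ether. The chosen plan forms the C–O bond at a cationic carbon under mild oxidation, Alternative 1 by acyl substitution on a hindered alkoxide. Alternative 1 would need about eleven to twelve operations against eight.

**Alternative 2:** The cut is the enol C–O bond, and with it the position of the ring alkene.

- *Forward step:* the prochiral ketone 4-oxo-1-(propan-2-yl)cyclohexyl 4-[(tert-butyldimethylsilyl)oxy]-3,5-bis(3-methylbut-2-en-1-yl)benzoate A4 would be deprotonated at one of its two enantiotopic α-methylenes by one antipode of lithium bis(1-phenylethyl)amide with LiCl. The enolate would be trapped with PhNTf2 to the enol triflate A5, which is identical with 13.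
- *In its favour:* stereocentre and alkene position are fixed in one operation that replaces steps 5 and 6 of the chosen route; at this stage Alternative 2 is shorter by one step and is the better plan. The chair with equatorial isopropyl and axial acyloxy gives the base a well-defined substrate, and the chiral amine can be recovered. The last two steps are the same as in the chosen plan, so the plans are equal there.
- *Against it:* the base is stoichiometric and needs −78 °C or below. Such deprotonations are most selective under an in-situ silyl chloride quench, while sulfonimide trapping is an external quench; this may cost selectivity or add a step through the silyl enol ether. A4 must still be made. From a mono-protected diketone by isopropyl-Grignard addition and acylation, the hindered tertiary acylation returns. From 10 by exhaustive conjugate reduction, the dearomatisation is still needed.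
- *Comparison:* the ester bond is not addressed by this cut at all, so it complements the chosen key step more than it competes with it. It is kept as the fallback for step 5.

**Alternative 3:** The cut removes the C1–C2 and C5–C6 bonds of ring B.

- *Forward step:* isoprene A6 would add to the α-aroyloxyacrolein 3-oxoprop-1-en-2-yl 4-[(tert-butyldimethylsilyl)oxy]-3,5-bis(3-methylbut-2-en-1-yl)benzoate A7 under a chiral 1,1'-binaphthyl-2,2'-diammonium bis(triflimide) catalyst. The product would be the aldehyde (1R)-1-formyl-4-methylcyclohex-3-en-1-yl 4-[(tert-butyldimethylsilyl)oxy]-3,5-bis(3-methylbut-2-en-1-yl)benzoate A8.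
- *In its favour:* ring B, the oxygenated quaternary stereocentre and the 1,4-placement of the methyl group come from one catalytic step. For the methyl position this is the better plan, since no enol triflate and no palladium are needed. The ester is made on an enol and not on a tertiary alcohol, which makes it the equal of the chosen plan on that point. The prenyl alkenes are not dienes and should stay out of the cycloaddition.
- *Against it:* A8 carries a formyl group where isopropyl must stand. Conversion needs methyl addition, oxidation, methylenation and hydrogenation of a 1,1-disubstituted alkene beside three trisubstituted ones, about four steps. These pass through an alkoxide next to the tertiary ester, which invites a 1,2-acyl shift. The strongly acidic ammonium triflimide catalyst threatens the prenyl chains and the aryl silyl ether. A7 is a polymerisable enal that must be made from the valuable acid.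
- *Comparison:* Alternative 3 builds ring B from two C–C bonds and sets C1 directly, whereas the chosen plan takes ring B ready-made from a phenol and sets C1 afterwards. The step count would be about eleven against eight.

Key step: step 4

Assumption: the sense of induction of the chiral copper hydride catalyst on a 4-acyloxy-4-alkyl dienone is not predicted here; both ligand antipodes are commercial, and the route takes the one that delivers (S)-11.

## Route

Step 1
Reactants: 1 4-iodophenol; 2 prenyl bromide (1-bromo-3-methylbut-2-ene)
Product: 4 4-iodo-2,6-bis(3-methylbut-2-en-1-yl)phenol, via 4-iodo-2-prenylphenol 3 (not isolated)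
Conditions: NaH (2.2 equiv), 2 (2.2 equiv), toluene, 0 °C → rt
Reagents that add atoms: none
Why: Ortho C-alkylation of a sodium phenoxide in a non-polar solvent: the aggregated ion pair in toluene shields oxygen and the ortho carbon attacks the primary carbon of the allylic bromide (SN2, linear prenyl), after which the dienone tautomerises to the phenol. A second deprotonation–alkylation fills the other ortho position; the para position is blocked by iodine.

Step 2
Reactants: 4 4-iodo-2,6-bis(3-methylbut-2-en-1-yl)phenol
Product: 5 tert-butyl[4-iodo-2,6-bis(3-methylbut-2-en-1-yl)phenoxy]dimethylsilane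
Conditions: TBSCl, imidazole, DMF, rt
Reagents that add atoms: tert-butyldimethylsilyl chloride, CC(C)(C)[Si](C)(C)Cl
Why: Imidazole-mediated O-silylation of a phenol; the two ortho substituents are attached through CH2 groups, so the oxygen remains accessible. The silyl ether removes the acidic O–H before metalation and keeps this phenol out of the later oxidation.

Step 3
Reactants: 5 tert-butyl[4-iodo-2,6-bis(3-methylbut-2-en-1-yl)phenoxy]dimethylsilane
Product: 7 4-[(tert-butyldimethylsilyl)oxy]-3,5-bis(3-methylbut-2-en-1-yl)benzoic acid, via arylmagnesium chloride 6 (not isolated)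
Conditions: i-PrMgCl·LiCl, THF, −15 → 0 °C; CO2 (dry gas), −20 °C → rt; then 1 M HCl to pH 3, 0 °C
Reagents that add atoms: carbon dioxide, O=C=O
Why: Iodine–magnesium exchange of an aryl iodide followed by carboxylation of the aryl Grignard reagent. The mild magnesium reagent should not deprotonate the benzylic–allylic CH2 groups, and the metal sits para to the silyloxy group, so no silyl migration can occur; the acid is obtained with the silyl ether already in place.

Step 4
Reactants: 7 4-[(tert-butyldimethylsilyl)oxy]-3,5-bis(3-methylbut-2-en-1-yl)benzoic acid; 8 4-isopropylphenol (4-(propan-2-yl)phenol)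
Product: 10 4-oxo-1-(propan-2-yl)cyclohexa-2,5-dien-1-yl 4-[(tert-butyldimethylsilyl)oxy]-3,5-bis(3-methylbut-2-en-1-yl)benzoate, via bis(aroyloxy)iodobenzene 9 (not isolated)
Conditions: 7 (2.05 equiv), PhI(OAc)2 (1.0 equiv), PhCl, 45 °C, 20 mbar (AcOH removed); then 8 (1.0 equiv, added over 1 h), CH2Cl2–MeCN, −20 → 0 °C
Reagents that add atoms: none
Why: Both acetates of PhI(OAc)2 are exchanged for the carboxylate of 7, driven by evaporation of acetic acid, to give the trivalent iodine reagent 9; phenol 8 then displaces one carboxylate at iodine, and reductive loss of iodobenzene leaves a phenoxenium-type species whose positive charge is largest at the para carbon, where the released carboxylate adds and forms the tertiary C1–O ester bond. The closest known reaction type is the oxidative dearomatisation of 4-alkylphenols with PhI(OAc)2 or PhI(O2CR)2 to 4-acyloxycyclohexa-2,5-dienones (para-quinol esters). No ring is closed and no stereocentre is formed: C1 becomes fully substituted but lies on the mirror plane of 10. The step needs para over ortho attack, which the charge distribution of the 4-alkylphenoxenium ion favours and which is protected by the absence of any smaller nucleophile (acetic acid stripped off, no water or alcohol). It needs carboxylate addition to outrun loss of the isopropyl methine proton to the quinone methide, which low temperature, a non-basic medium and carboxylate released next to the cation should favour. It needs the oxidant to spare the four prenyl alkenes and ring A, which should hold because free phenol 8 is by far the best ligand and reductant for trivalent iodine, while the phenol of 7 is a silyl ether on a ring deactivated by the carboxyl group. Slow addition of 8 keeps free phenol scarce and should suppress phenol–phenol coupling; the second carboxylate ligand is returned as 7 and can be recovered.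

Step 5
Reactants: 10 4-oxo-1-(propan-2-yl)cyclohexa-2,5-dien-1-yl 4-[(tert-butyldimethylsilyl)oxy]-3,5-bis(3-methylbut-2-en-1-yl)benzoate
Product: 11 (1S)-4-oxo-1-(propan-2-yl)cyclohex-2-en-1-yl 4-[(tert-butyldimethylsilyl)oxy]-3,5-bis(3-methylbut-2-en-1-yl)benzoate
Conditions: Cu(OAc)2 (5 mol %), (R)-DTBM-SEGPHOS (5.5 mol %), (EtO)2MeSiH (1.1 equiv), t-BuOH (1.1 equiv), toluene, −30 °C
Reagents that add atoms: none
Why: Enantioselective conjugate reduction by a ligated monovalent copper hydride, used as a desymmetrisation of a 4,4-disubstituted cyclohexa-2,5-dienone: hydride goes to one β-carbon (C6), t-BuOH protonates the copper enolate and the silane regenerates the hydride. C1 becomes stereogenic under catalyst control: hydride should approach the ring face opposite the isopropyl group, and on that face the chiral bisphosphine distinguishes the two enantiotopic enone units, so that the C5–C6 arm is saturated and C1 is (S) (S only because the remaining vinylic arm outranks isopropyl). One equivalent of silane and the lower electrophilicity of enone 11 compared with the cross-conjugated dienone 10 should hold the reaction at 11.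

Step 6
Reactants: 11 (1S)-4-oxo-1-(propan-2-yl)cyclohex-2-en-1-yl 4-[(tert-butyldimethylsilyl)oxy]-3,5-bis(3-methylbut-2-en-1-yl)benzoate
Product: 13 (1R)-1-(propan-2-yl)-4-[(trifluoromethanesulfonyl)oxy]cyclohex-3-en-1-yl 4-[(tert-butyldimethylsilyl)oxy]-3,5-bis(3-methylbut-2-en-1-yl)benzoate, via lithium enolate 12 (not isolated)
Conditions: LiBH(sec-Bu)3 (1.05 equiv), THF, −78 °C; PhNTf2 (1.2 equiv), −78 → 0 °C
Reagents that add atoms: N-phenylbis(trifluoromethanesulfonimide), O=S(=O)(N(c1ccccc1)S(=O)(=O)C(F)(F)F)C(F)(F)F
Why: 1,4-Reduction of a β-unsubstituted cyclohexenone by a bulky trialkylborohydride followed by O-sulfonylation of the enolate: hydride adds to C2, the aprotic medium keeps lithium enolate 12 on the C3=C4 side, and PhNTf2 traps it on oxygen. No bond at C1 is touched, so the configuration is carried over (the descriptor becomes R only because the C2 arm is now sp3); the ester of a tertiary alcohol and the aryl silyl ether should not react with the hindered borohydride at −78 °C.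

Step 7
Reactants: 13 (1R)-1-(propan-2-yl)-4-[(trifluoromethanesulfonyl)oxy]cyclohex-3-en-1-yl 4-[(tert-butyldimethylsilyl)oxy]-3,5-bis(3-methylbut-2-en-1-yl)benzoate
Product: 14 (1R)-4-methyl-1-(propan-2-yl)cyclohex-3-en-1-yl 4-[(tert-butyldimethylsilyl)oxy]-3,5-bis(3-methylbut-2-en-1-yl)benzoate
Conditions: Pd(PPh3)4 (5 mol %), (MeBO)3 (1.0 equiv), K2CO3 (3 equiv), 1,4-dioxane, 80 °C
Reagents that add atoms: trimethylboroxine, CB1OB(C)OB(C)O1
Why: Suzuki–Miyaura coupling of an alkenyl triflate with trimethylboroxine: zerovalent palladium inserts into the C4–O bond, the carbonate-activated boroxine transfers methyl, and reductive elimination gives the trisubstituted alkene where the triflate stood. The ester at C1 is homoallylic, not allylic, so palladium cannot ionise it; partial loss of the silyl group under the basic conditions would do no harm, since step 8 removes it.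

Step 8
Reactants: 14 (1R)-4-methyl-1-(propan-2-yl)cyclohex-3-en-1-yl 4-[(tert-butyldimethylsilyl)oxy]-3,5-bis(3-methylbut-2-en-1-yl)benzoate
Product: 15 (1R)-4-methyl-1-(propan-2-yl)cyclohex-3-en-1-yl 4-hydroxy-3,5-bis(3-methylbut-2-en-1-yl)benzoate
Conditions: Bu4NF (1.2 equiv), AcOH (1.2 equiv), THF, 0 °C
Reagents that add atoms: none
Why: Fluoride-induced cleavage of an aryl silyl ether, driven by Si–F bond formation; acetic acid buffers the phenoxide. The tertiary ester and the three alkenes should not react with buffered fluoride, so C1 stays (R).

## Compound list

1 | 4-iodophenol | Oc1ccc(I)cc1 | starting material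
2 | prenyl bromide (1-bromo-3-methylbut-2-ene) | CC(C)=CCBr | starting material
3 | 4-iodo-2-(3-methylbut-2-en-1-yl)phenol | CC(C)=CCc1cc(I)ccc1O | intermediate
4 | 4-iodo-2,6-bis(3-methylbut-2-en-1-yl)phenol | CC(C)=CCc1cc(I)cc(CC=C(C)C)c1O | intermediate
5 | tert-butyl[4-iodo-2,6-bis(3-methylbut-2-en-1-yl)phenoxy]dimethylsilane | CC(C)=CCc1cc(I)cc(CC=C(C)C)c1O[Si](C)(C)C(C)(C)C | intermediate
6 | {4-[(tert-butyldimethylsilyl)oxy]-3,5-bis(3-methylbut-2-en-1-yl)phenyl}magnesium chloride | CC(C)=CCc1cc([Mg]Cl)cc(CC=C(C)C)c1O[Si](C)(C)C(C)(C)C | intermediate
7 | 4-[(tert-butyldimethylsilyl)oxy]-3,5-bis(3-methylbut-2-en-1-yl)benzoic acid | CC(C)=CCc1cc(C(=O)O)cc(CC=C(C)C)c1O[Si](C)(C)C(C)(C)C | intermediate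
8 | 4-isopropylphenol | CC(C)c1ccc(O)cc1 | starting material
9 | [bis({4-[(tert-butyldimethylsilyl)oxy]-3,5-bis(3-methylbut-2-en-1-yl)benzoyl}oxy)iodo]benzene | CC(C)=CCc1cc(C(=O)OI(OC(=O)c2cc(CC=C(C)C)c(O[Si](C)(C)C(C)(C)C)c(CC=C(C)C)c2)c2ccccc2)cc(CC=C(C)C)c1O[Si](C)(C)C(C)(C)C | intermediate
10 | 4-oxo-1-(propan-2-yl)cyclohexa-2,5-dien-1-yl 4-[(tert-butyldimethylsilyl)oxy]-3,5-bis(3-methylbut-2-en-1-yl)benzoate | CC(C)=CCc1cc(C(=O)OC2(C(C)C)C=CC(=O)C=C2)cc(CC=C(C)C)c1O[Si](C)(C)C(C)(C)C | intermediate
11 | (1S)-4-oxo-1-(propan-2-yl)cyclohex-2-en-1-yl 4-[(tert-butyldimethylsilyl)oxy]-3,5-bis(3-methylbut-2-en-1-yl)benzoate | CC(C)=CCc1cc(C(=O)O[C@@]2(C(C)C)C=CC(=O)CC2)cc(CC=C(C)C)c1O[Si](C)(C)C(C)(C)C | intermediate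
12 | lithium (4R)-4-({4-[(tert-butyldimethylsilyl)oxy]-3,5-bis(3-methylbut-2-en-1-yl)benzoyl}oxy)-4-(propan-2-yl)cyclohex-1-en-1-olate | CC(C)=CCc1cc(C(=O)O[C@@]2(C(C)C)CC=C(O[Li])CC2)cc(CC=C(C)C)c1O[Si](C)(C)C(C)(C)C | intermediate
13 | (1R)-1-(propan-2-yl)-4-[(trifluoromethanesulfonyl)oxy]cyclohex-3-en-1-yl 4-[(tert-butyldimethylsilyl)oxy]-3,5-bis(3-methylbut-2-en-1-yl)benzoate | CC(C)=CCc1cc(C(=O)O[C@@]2(C(C)C)CC=C(OS(=O)(=O)C(F)(F)F)CC2)cc(CC=C(C)C)c1O[Si](C)(C)C(C)(C)C | intermediate
14 | (1R)-4-methyl-1-(propan-2-yl)cyclohex-3-en-1-yl 4-[(tert-butyldimethylsilyl)oxy]-3,5-bis(3-methylbut-2-en-1-yl)benzoate | CC(C)=CCc1cc(C(=O)O[C@@]2(C(C)C)CC=C(C)CC2)cc(CC=C(C)C)c1O[Si](C)(C)C(C)(C)C | intermediate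
15 | (1R)-4-methyl-1-(propan-2-yl)cyclohex-3-en-1-yl 4-hydroxy-3,5-bis(3-methylbut-2-en-1-yl)benzoate (CNP0120997.1) | CC(C)=CCc1cc(C(=O)O[C@@]2(C(C)C)CC=C(C)CC2)cc(CC=C(C)C)c1O | target

## Step count and least certain steps

Total: 8 steps. Longest linear sequence: 8 steps (1 → 15); 8 enters at step 4 without prior steps.

**Step 4 (key step).** The carboxylate has to add to a para carbon that carries an isopropyl group. Capture may therefore be slow, and loss of the methine proton from the cationic intermediate (quinone methide formation), attack at the ortho carbon, or oxidation of the prenyl alkenes by unconsumed trivalent iodine may take over.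
Fallback: it sets out from 8 and 7 and comes back at 10. Oxidation of 8 with PhI(OAc)2 in MeCN–H2O, where water is the small nucleophile, should give 4-hydroxy-4-(propan-2-yl)cyclohexa-2,5-dien-1-one F1. Acid 7 is turned under neutral conditions with 1-chloro-N,N,2-trimethylprop-1-en-1-amine into 4-[(tert-butyldimethylsilyl)oxy]-3,5-bis(3-methylbut-2-en-1-yl)benzoyl chloride F2. Acylation of F1 with F2 (Et3N, DMAP, CH2Cl2) then forms the acyl C–O bond of 10 in place of the alkyl C–O bond.

**Step 5.** Hydride delivery anti to isopropyl and anti to the acyloxy group pair with opposite enantiotopic alkenes, so weak facial discrimination would erode the enantioselectivity. Further risks are over-reduction to the achiral saturated ketone and ionisation of the C1–O bond at the copper enolate stage with return to an arene.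
Fallback: it sets out from 10 and comes back at 13, bypassing step 6 as well. Exhaustive conjugate reduction with catalytic [(Ph3P)CuH]6, excess (EtO)2MeSiH and t-BuOH gives the prochiral ketone 4-oxo-1-(propan-2-yl)cyclohexyl 4-[(tert-butyldimethylsilyl)oxy]-3,5-bis(3-methylbut-2-en-1-yl)benzoate F3. Enantiotopic deprotonation with lithium bis[(R)-1-phenylethyl]amide or its antipode and LiCl in THF at −78 °C, then trapping with PhNTf2, leads to 13.

**Step 6.** The β-carbon is next to the fully substituted C1, so hydride attack at the carbonyl carbon (1,2-reduction) may compete. Any proton exchange before sulfonylation would move the enolate to the other α-carbon and thereby lower the enantiomeric purity.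
Fallback: it sets out from 11 and comes back at 13. RhCl(PPh3)3-catalysed 1,4-hydrosilylation with Et3SiH (toluene, 50 °C) gives, without a free enolate, (1R)-1-(propan-2-yl)-4-[(triethylsilyl)oxy]cyclohex-3-en-1-yl 4-[(tert-butyldimethylsilyl)oxy]-3,5-bis(3-methylbut-2-en-1-yl)benzoate F4. CsF and PhNTf2 in DME convert F4 into 13. The enol Si–O bond is expected to be far more fluoride-labile than the hindered aryl Si–O bond, but concurrent cleavage of the aryl silyl ether is the weak point of this detour.

**Step 1.** O-alkylation, arrest after one alkylation and attack through the tertiary allylic terminus can all compete with the double ortho C-alkylation and would lower the mass balance.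
Fallback: it sets out from 2 and comes back at 7, replacing steps 1 to 3. Commercial methyl 3,5-dibromo-4-hydroxybenzoate F5 is silylated (TBSCl, imidazole, DMF) to methyl 3,5-dibromo-4-[(tert-butyldimethylsilyl)oxy]benzoate F6. Bromide 2 is converted with zinc dust and LiCl in THF into prenylzinc bromide F7, which is coupled twice with F6 under Pd(OAc)2 and the biarylphosphine CPhos (linear-selective Negishi allylation). This gives methyl 4-[(tert-butyldimethylsilyl)oxy]-3,5-bis(3-methylbut-2-en-1-yl)benzoate F8. Cleavage of the methyl ester with Me3SnOH in 1,2-dichloroethane at 80 °C, which should leave the aryl silyl ether in place, gives 7.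

## Further compounds

F1 | step 4 | 4-hydroxy-4-(propan-2-yl)cyclohexa-2,5-dien-1-one | CC(C)C1(O)C=CC(=O)C=C1
F2 | step 4 | 4-[(tert-butyldimethylsilyl)oxy]-3,5-bis(3-methylbut-2-en-1-yl)benzoyl chloride | CC(C)=CCc1cc(C(=O)Cl)cc(CC=C(C)C)c1O[Si](C)(C)C(C)(C)C
F3 | step 5 | 4-oxo-1-(propan-2-yl)cyclohexyl 4-[(tert-butyldimethylsilyl)oxy]-3,5-bis(3-methylbut-2-en-1-yl)benzoate | CC(C)=CCc1cc(C(=O)OC2(C(C)C)CCC(=O)CC2)cc(CC=C(C)C)c1O[Si](C)(C)C(C)(C)C
F4 | step 6 | (1R)-1-(propan-2-yl)-4-[(triethylsilyl)oxy]cyclohex-3-en-1-yl 4-[(tert-butyldimethylsilyl)oxy]-3,5-bis(3-methylbut-2-en-1-yl)benzoate | CC(C)=CCc1cc(C(=O)O[C@@]2(C(C)C)CC=C(O[Si](CC)(CC)CC)CC2)cc(CC=C(C)C)c1O[Si](C)(C)C(C)(C)C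
F5 | step 1 | methyl 3,5-dibromo-4-hydroxybenzoate | COC(=O)c1cc(Br)c(O)c(Br)c1
F6 | step 1 | methyl 3,5-dibromo-4-[(tert-butyldimethylsilyl)oxy]benzoate | COC(=O)c1cc(Br)c(O[Si](C)(C)C(C)(C)C)c(Br)c1
F7 | step 1 | prenylzinc bromide ((3-methylbut-2-en-1-yl)zinc bromide) | CC(C)=CC[Zn]Br
F8 | step 1 | methyl 4-[(tert-butyldimethylsilyl)oxy]-3,5-bis(3-methylbut-2-en-1-yl)benzoate | COC(=O)c1cc(CC=C(C)C)c(O[Si](C)(C)C(C)(C)C)c(CC=C(C)C)c1
A1 | alternative 1 | (4R)-7-methyl-4-(propan-2-yl)octa-1,7-dien-4-ol | C=CC[C@@](O)(C(C)C)CCC(C)=C
A2 | alternative 1 | (4R)-7-methyl-4-(propan-2-yl)octa-1,7-dien-4-yl 4-[(tert-butyldimethylsilyl)oxy]-3,5-bis(3-methylbut-2-en-1-yl)benzoate | CC(C)=CCc1cc(C(=O)O[C@](CC=C)(C(C)C)CCC(C)=C)cc(CC=C(C)C)c1O[Si](C)(C)C(C)(C)C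
A3 | alternative 1 | (1R)-4-methyl-1-(propan-2-yl)cyclohex-3-en-1-yl 4-[(tert-butyldimethylsilyl)oxy]-3,5-bis(3-methylbut-2-en-1-yl)benzoate (identical with 14) | CC(C)=CCc1cc(C(=O)O[C@@]2(C(C)C)CC=C(C)CC2)cc(CC=C(C)C)c1O[Si](C)(C)C(C)(C)C
A4 | alternative 2 | 4-oxo-1-(propan-2-yl)cyclohexyl 4-[(tert-butyldimethylsilyl)oxy]-3,5-bis(3-methylbut-2-en-1-yl)benzoate (identical with F3) | CC(C)=CCc1cc(C(=O)OC2(C(C)C)CCC(=O)CC2)cc(CC=C(C)C)c1O[Si](C)(C)C(C)(C)C
A5 | alternative 2 | (1R)-1-(propan-2-yl)-4-[(trifluoromethanesulfonyl)oxy]cyclohex-3-en-1-yl 4-[(tert-butyldimethylsilyl)oxy]-3,5-bis(3-methylbut-2-en-1-yl)benzoate (identical with 13) | CC(C)=CCc1cc(C(=O)O[C@@]2(C(C)C)CC=C(OS(=O)(=O)C(F)(F)F)CC2)cc(CC=C(C)C)c1O[Si](C)(C)C(C)(C)C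
A6 | alternative 3 | isoprene (2-methylbuta-1,3-diene) | C=CC(C)=C
A7 | alternative 3 | 3-oxoprop-1-en-2-yl 4-[(tert-butyldimethylsilyl)oxy]-3,5-bis(3-methylbut-2-en-1-yl)benzoate | CC(C)=CCc1cc(C(=O)OC(=C)C=O)cc(CC=C(C)C)c1O[Si](C)(C)C(C)(C)C
A8 | alternative 3 | (1R)-1-formyl-4-methylcyclohex-3-en-1-yl 4-[(tert-butyldimethylsilyl)oxy]-3,5-bis(3-methylbut-2-en-1-yl)benzoate | CC(C)=CCc1cc(C(=O)O[C@@]2(C=O)CC=C(C)CC2)cc(CC=C(C)C)c1O[Si](C)(C)C(C)(C)C
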